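**Plan**

- Retrosynthesis: the six C–Br bonds are cut first, five back to C–H and the one at C4' back to a carboxyl group; ring B is then opened at C2'–C3' and C4'–C5'.
- This leaves an α-(pyrrol-2-yl) tosylmethyl isocyanide (ring A plus C2'–N1'–C5') and methyl acrylate (C3'–C4'). The isocyanide is traced through its formamide to pyrrole-2-carboxaldehyde, formamide and p-toluenesulfinic acid.
- Enabling feature: ring B carries ring A on C2' and only bromine on C3', C4' and C5'. A 2,4-disubstituted pyrrole whose C4' ester can later be exchanged for bromine therefore maps onto the isocyanide/acrylate pair.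
- Forward: ring A is bought as the aldehyde and N-tosylated, the aldehyde carbon is converted into the sulfonyl isocyanide, ring B is closed in one [3+2] annulation, and deprotection/saponification followed by exhaustive bromination finishes the synthesis.
- Stereochemistry: the target has no stereocentres; the racemic sp3 centres that appear on the way are erased when ring B aromatises.

Key step: step 4

Remark: primed locants (N1', C2'–C5') denote ring B, the ring built in the route, and unprimed ones ring A; p-toluenesulfinic acid is assumed to be used as the commercial free acid, dried before use.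

**Route**

Step 1
Reactants: 1 pyrrole-2-carboxaldehyde
Product: 2 1-tosyl-1H-pyrrole-2-carbaldehyde
Conditions: NaH, THF, 0 °C; then TsCl, 0 °C to rt
Reagents that add atoms: p-toluenesulfonyl chloride, Cc1ccc(cc1)S(=O)(=O)Cl
Why: N-sulfonylation of the sodium pyrrolide, whose formation is eased by the 2-formyl group, should proceed cleanly at nitrogen with the hard sulfonyl chloride.

Step 2
Reactants: 2 1-tosyl-1H-pyrrole-2-carbaldehyde; 3 formamide; 4 p-toluenesulfinic acid
Product: 6 N-[(1-tosyl-1H-pyrrol-2-yl)(tosyl)methyl]formamide (racemic), via bis-formamide aminal 5 (not isolated)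
Conditions: HCONH2 (excess), TMSCl, toluene/MeCN, 50 °C; then TolSO2H, 50 °C
Reagents that add atoms: none
Why: In this three-component amidoalkylation (Mannich-type α-amido sulfone synthesis) the TMSCl-promoted condensation gives aminal 5, which should ionise to an N-formyliminium ion that the sulfinic acid captures through sulfur, the N-tosyl group keeping the aldehyde electrophilic and the pyrrole acid-stable.

Step 3
Reactants: 6 N-[(1-tosyl-1H-pyrrol-2-yl)(tosyl)methyl]formamide
Product: 7 (1-tosyl-1H-pyrrol-2-yl)(tosyl)methyl isocyanide (racemic)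
Conditions: POCl3, Et3N, THF, −5 to 5 °C
Reagents that add atoms: none
Why: Formamide dehydration (O-phosphorylation followed by base-induced α-elimination) is the standard entry to α-substituted tosylmethyl isocyanides and should be run cold because such isocyanides are heat-sensitive.

Step 4
Reactants: 7 (1-tosyl-1H-pyrrol-2-yl)(tosyl)methyl isocyanide; 8 methyl acrylate
Product: 10 methyl 5-(1-tosyl-1H-pyrrol-2-yl)-1H-pyrrole-3-carboxylate, via sulfonyl pyrroline adduct 9 (not isolated)
Conditions: methyl acrylate (1.5 equiv), DBU (1.5 equiv), MeCN, 0 °C to rt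
Reagents that add atoms: none
Why: DBU should deprotonate 7 at the carbon flanked by isocyanide, sulfone and ring A, the carbanion adds to the β-carbon of methyl acrylate (C2'–C3'), the resulting ester enolate attacks the isocyanide carbon (C4'–C5'), and protonation of the imidoyl anion gives pyrroline 9. Base-mediated loss of p-toluenesulfinate across C2'–C3' and a proton shift from C4' to nitrogen then aromatise ring B. The closest known reaction is the van Leusen pyrrole synthesis with α-aryl tosylmethyl isocyanides and acrylates, here applied to an N-sulfonylpyrrolyl-substituted reagent. Ring B closes in an anionic 5-endo-dig mode at the isocyanide carbon. No stereocentre is created that survives, since the centre of 7 and the two of 9 disappear on aromatisation. The step needs regiocontrol, which Michael polarity supplies by placing the ester on C4' away from ring A, and a carbanion that does not expel sulfinate prematurely, which the N-tosyl group on ring A secures by tying up the pyrrole lone pair (no azafulvene pathway) and by acidifying the α-C–H.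

Step 5
Reactants: 10 methyl 5-(1-tosyl-1H-pyrrol-2-yl)-1H-pyrrole-3-carboxylate
Product: 11 5-(1H-pyrrol-2-yl)-1H-pyrrole-3-carboxylic acid
Conditions: KOH (excess), 1,4-dioxane/H2O, 90 °C, argon; then 1 M HCl to pH 3–4, 0 °C
Reagents that add atoms: potassium hydroxide, [K+].[OH-]
Why: Alkaline N-desulfonylation (hydroxide attack at sulfur with pyrrolide as leaving group) and ester saponification should occur in the same pot, the alcohol-free medium avoiding sulfonate esters that could N-alkylate the pyrrolide.

Step 6
Reactants: 11 5-(1H-pyrrol-2-yl)-1H-pyrrole-3-carboxylic acid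
Product: 12 3,3',4,4',5,5'-hexabromo-1H,1'H-2,2'-bipyrrole
Conditions: Br2 (6.5 equiv), NaOAc, AcOH, 10 °C to rt, dark; aq. Na2S2O3 quench
Reagents that add atoms: bromine, BrBr
Why: Electrophilic aromatic bromination should substitute the five free C–H positions of the electron-rich bipyrrole, and ipso-bromodecarboxylation (attack at the carboxyl-bearing C4' and loss of CO2 from the σ-complex) is the classical replacement of a pyrrole carboxyl group by bromine.

**Compound list**

1 | pyrrole-2-carboxaldehyde | O=Cc1ccc[nH]1 | starting material
2 | 1-tosyl-1H-pyrrole-2-carbaldehyde | O=Cc1cccn1S(=O)(=O)c1ccc(C)cc1 | intermediate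
3 | formamide | NC=O | starting material
4 | p-toluenesulfinic acid | Cc1ccc(cc1)S(=O)O | starting material
5 | N,N'-[(1-tosyl-1H-pyrrol-2-yl)methanediyl]diformamide (bis-formamide aminal) | O=CNC(NC=O)c1cccn1S(=O)(=O)c1ccc(C)cc1 | intermediate (not isolated)
6 | N-[(1-tosyl-1H-pyrrol-2-yl)(tosyl)methyl]formamide, racemic | O=CNC(c1cccn1S(=O)(=O)c1ccc(C)cc1)S(=O)(=O)c1ccc(C)cc1 | intermediate
7 | (1-tosyl-1H-pyrrol-2-yl)(tosyl)methyl isocyanide, racemic | Cc1ccc(cc1)S(=O)(=O)C([N+]#[C-])c1cccn1S(=O)(=O)c1ccc(C)cc1 | intermediate
8 | methyl acrylate | C=CC(=O)OC | starting material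
9 | methyl 2-tosyl-2-(1-tosyl-1H-pyrrol-2-yl)-3,4-dihydro-2H-pyrrole-4-carboxylate (sulfonyl pyrroline adduct, mixture of racemic diastereomers) | COC(=O)C1CC(N=C1)(c1cccn1S(=O)(=O)c1ccc(C)cc1)S(=O)(=O)c1ccc(C)cc1 | intermediate (not isolated)
10 | methyl 5-(1-tosyl-1H-pyrrol-2-yl)-1H-pyrrole-3-carboxylate | COC(=O)c1c[nH]c(c1)-c1cccn1S(=O)(=O)c1ccc(C)cc1 | intermediate
11 | 5-(1H-pyrrol-2-yl)-1H-pyrrole-3-carboxylic acid | OC(=O)c1c[nH]c(c1)-c1ccc[nH]1 | intermediate
12 | 3,3',4,4',5,5'-hexabromo-1H,1'H-2,2'-bipyrrole | Brc1[nH]c(-c2[nH]c(Br)c(Br)c2Br)c(Br)c1Br | target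

**Step count**

Total steps: 6. Longest linear sequence: 6 steps (1 to 12).

**Steps most likely to fail**

1. Step 4. The tertiary carbanion of 7 is crowded by the neighbouring N-tosyl group and may add to the acrylate more slowly than the isocyanide degrades under base or the acrylate oligomerises; the sulfinate may also be slow to leave the pyrroline. The fallback builds ring B by a different [3+2] process; it sets out from 2 and 8 and returns at 12. Condensation of 2 with glycine methyl ester hydrochloride (Et3N, MgSO4, CH2Cl2) should give methyl N-[(E)-(1-tosyl-1H-pyrrol-2-yl)methylidene]glycinate F1. Its silver azomethine ylide (AgOAc, Et3N, toluene, rt) should add to methyl acrylate 8 to give dimethyl 5-(1-tosyl-1H-pyrrol-2-yl)pyrrolidine-2,4-dicarboxylate F2, racemic and of no stereochemical consequence. Dehydrogenation with DDQ in hot toluene should give dimethyl 5-(1-tosyl-1H-pyrrol-2-yl)-1H-pyrrole-2,4-dicarboxylate F3. KOH under the conditions of step 5 should give 5-(1H-pyrrol-2-yl)-1H-pyrrole-2,4-dicarboxylic acid F4. Br2/NaOAc/AcOH, with two ipso-bromodecarboxylations and four C–H brominations, should then deliver 12.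

2. Step 2. The amidoalkylation is reversible: the aminal may ionise poorly at this hindered aldehyde carbon, or the α-amido sulfone may lose sulfinate again during isolation. The fallback changes the activating and leaving group on the isocyanide carbon; it sets out from 2 and returns at 10. Condensation of 2 with 1H-benzotriazole and formamide in refluxing toluene with azeotropic removal of water should give N-[(1H-benzotriazol-1-yl)(1-tosyl-1H-pyrrol-2-yl)methyl]formamide F5. Dehydration with POCl3/Et3N should give 1-[isocyano(1-tosyl-1H-pyrrol-2-yl)methyl]-1H-benzotriazole F6. Annulation of F6 with methyl acrylate 8 (t-BuOK, THF, low temperature), with benzotriazolide leaving in place of sulfinate, should give 10.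

3. Step 6. The ipso-substitution at C4' may stall once ring B already carries two bromines, leaving a brominated acid, or the electron-rich bipyrrole may be degraded oxidatively by bromine. The fallback separates loss of the carboxyl group from halogenation; it sets out from 11 and returns at 12. Protodecarboxylation by heating 11 with NaOH in ethylene glycol (about 190 °C, argon) should give 1H,1'H-2,2'-bipyrrole F7. Exhaustive bromination of its six C–H positions with NBS (6 equiv, THF, −78 °C to rt) should give 12.

**Further compounds**

F1 | step 4 | methyl N-[(E)-(1-tosyl-1H-pyrrol-2-yl)methylidene]glycinate | COC(=O)C/N=C/c1cccn1S(=O)(=O)c1ccc(C)cc1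
F2 | step 4 | dimethyl 5-(1-tosyl-1H-pyrrol-2-yl)pyrrolidine-2,4-dicarboxylate (racemic, mixture of diastereomers) | COC(=O)C1CC(C(=O)OC)C(N1)c1cccn1S(=O)(=O)c1ccc(C)cc1
F3 | step 4 | dimethyl 5-(1-tosyl-1H-pyrrol-2-yl)-1H-pyrrole-2,4-dicarboxylate | COC(=O)c1cc(C(=O)OC)c([nH]1)-c1cccn1S(=O)(=O)c1ccc(C)cc1
F4 | step 4 | 5-(1H-pyrrol-2-yl)-1H-pyrrole-2,4-dicarboxylic acid | OC(=O)c1cc(C(=O)O)c([nH]1)-c1ccc[nH]1
F5 | step 2 | N-[(1H-benzotriazol-1-yl)(1-tosyl-1H-pyrrol-2-yl)methyl]formamide (racemic) | O=CNC(n1nnc2ccccc12)c1cccn1S(=O)(=O)c1ccc(C)cc1
F6 | step 2 | 1-[isocyano(1-tosyl-1H-pyrrol-2-yl)methyl]-1H-benzotriazole (racemic) | [C-]#[N+]C(n1nnc2ccccc12)c1cccn1S(=O)(=O)c1ccc(C)cc1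
F7 | step 6 | 1H,1'H-2,2'-bipyrrole | c1c[nH]c(c1)-c1ccc[nH]1
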